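**Retrosynthetic overview**
1. Ring C is closed last. The cis-aminal opens to an (S)-3,3-dialkyl oxindole whose NHCO2Me chain supplies N1 and, after hydride reduction, the N-methyl carbon.
2. Key disconnection: the quaternary carbon comes from a 2-(2-aminoethyl)-3-prenylindole. The sequence is enantioselective C3 bromination, hydration at C2, then a semipinacol 1,2-shift of the aminoethyl chain from C2 to C3.
3. The 3-prenyl group comes from prenol by C3 allylation. Ring B comes from Sonogashira coupling and 5-endo-dig hydroamination of an o-iodoaniline with a homopropargyl carbamate (but-3-yn-1-amine plus methyl chloroformate).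
4. Ring D comes from Sonogashira coupling and cycloisomerisation of an o-iodophenol with 2-methylbut-3-yn-2-ol. The halogens I, Br and I are placed by SEAr on 3-aminophenol (ring A), and Br also serves as a blocking group.
5. Ring order: A (bought) → D (furan) → B (pyrrole, later indoline) → C (pyrrolidine).

The catalyst for the new bromination is defined as the pseudoenantiomer, (DHQD)2PHAL or (DHQ)2PHAL, that gives the (R)-bromoindolenine. One calibration run settles the choice, and nothing else depends on it.

Locants: the tricycles keep indole numbering (N1, C2, C3, C3a, C4–C7, C7a). The furan is fused on C4–C5 with its O on C4, and its carbons are C2' (bears CMe2OH) and C3'. The target uses pyrrolo[2,3-b]indole numbering (N1, C2, C3, C3a, C4–C7, N8, C8a).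

**Route**

Step 1
Reactants: 1 3-aminophenol
Product: 3 5-amino-4-bromo-2-iodophenol, via 5-amino-2-iodophenol 2 (not isolated)
Conditions: NIS (1.00 equiv), MeCN, −20 °C, 2 h; then NBS (1.00 equiv), −20 → 0 °C, 1 h; recrystallise
Reagents that add atoms: N-iodosuccinimide O=C1CCC(=O)N1I; N-bromosuccinimide O=C1CCC(=O)N1Br
Why: Two consecutive electrophilic aromatic halogenations, in which iodine enters para to the stronger donor NH2 (ortho to OH) and bromine then takes the only other unhindered doubly activated carbon (ortho to NH2, para to OH), the carbon between OH and NH2 being the most crowded; no stereocenter is formed.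

Step 2
Reactants: 3 5-amino-4-bromo-2-iodophenol; 4 2-methylbut-3-yn-2-ol
Product: 6 2-(6-amino-5-bromo-1-benzofuran-2-yl)propan-2-ol, via alkynylphenol 5 (not isolated)
Conditions: PdCl2(PPh3)2 (2 mol %), CuI (4 mol %), Et3N (3 equiv), DMF, 25 → 55 °C
Reagents that add atoms: none
Why: Sonogashira coupling takes place at C–I only (the electron-rich C–Br bond is inert at 55 °C), and the o-alkynylphenol cycloisomerises 5-endo-dig under the same Pd/Cu/amine conditions to close ring D.

Step 3
Reactants: 6 2-(6-amino-5-bromo-1-benzofuran-2-yl)propan-2-ol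
Product: 7 2-(6-amino-5-bromo-7-iodo-1-benzofuran-2-yl)propan-2-ol
Conditions: NIS (1.05 equiv), DMF, 0 °C → rt, dark
Reagents that add atoms: N-iodosuccinimide O=C1CCC(=O)N1I
Why: SEAr iodination, in which C7 is the only free position ortho or para to NH2 (C5 is blocked by Br) and is also ortho to the ring oxygen, so it outruns furan C3.

Step 4
Reactants: 8 but-3-yn-1-amine; 9 methyl chloroformate
Product: 10 methyl but-3-yn-1-ylcarbamate
Conditions: NaOH (aq, 1.1 equiv), CH2Cl2, 0 °C
Reagents that add atoms: none
Why: Schotten–Baumann N-acylation, which masks the amine through all C–C bond formations and supplies the carbonyl carbon that becomes the N-methyl carbon.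

Step 5
Reactants: 7 2-(6-amino-5-bromo-7-iodo-1-benzofuran-2-yl)propan-2-ol; 10 methyl but-3-yn-1-ylcarbamate
Product: 12 methyl {2-[7-bromo-2'-(2-hydroxypropan-2-yl)-1H-furo[2',3':4,5]indol-2-yl]ethyl}carbamate, via alkynylaniline 11 (not isolated)
Conditions: PdCl2(PPh3)2 (3 mol %), CuI (6 mol %), Et3N (3 equiv), DMF, 25 °C, 4 h; then CuI (to 50 mol %), 100 °C, 8 h
Reagents that add atoms: none
Why: Sonogashira coupling at C–I is followed by copper-promoted 5-endo-dig hydroamination of the o-alkynylaniline (Castro-type indole synthesis), which closes ring B because the neutral aniline N is far more nucleophilic than the carbamate N–H.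

Step 6
Reactants: 12 methyl {2-[7-bromo-2'-(2-hydroxypropan-2-yl)-1H-furo[2',3':4,5]indol-2-yl]ethyl}carbamate; 13 3-methylbut-2-en-1-ol (prenol)
Product: 14 methyl {2-[7-bromo-2'-(2-hydroxypropan-2-yl)-3-(3-methylbut-2-en-1-yl)-1H-furo[2',3':4,5]indol-2-yl]ethyl}carbamate
Conditions: 13 (1.1 equiv), Pd(PPh3)4 (5 mol %), Et3B (30 mol %), THF, 50 °C
Reagents that add atoms: none
Why: Tsuji–Trost allylation with borane activation of the allylic alcohol, in which the π-prenylpalladium is attacked by the free indole C3 at its unsubstituted terminus to give the linear prenyl group, while carbamate N–H, tertiary OH and the hindered aryl bromide stay untouched.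

Step 7
Reactants: 14 methyl {2-[7-bromo-2'-(2-hydroxypropan-2-yl)-3-(3-methylbut-2-en-1-yl)-1H-furo[2',3':4,5]indol-2-yl]ethyl}carbamate
Product: 17 methyl {2-[(3S)-7-bromo-2'-(2-hydroxypropan-2-yl)-3-(3-methylbut-2-en-1-yl)-2-oxo-2,3-dihydro-1H-furo[2',3':4,5]indol-3-yl]ethyl}carbamate, via (R)-3-bromoindolenine 15 (not isolated), via bromo carbinolamine 16 (not isolated)
Conditions: (DHQD)2PHAL or (DHQ)2PHAL (hydroquinidine or hydroquinine 1,4-phthalazinediyl diether, 10 mol %, as the single pseudoenantiomer that gives (R)-15), PhCO2H (20 mol %), NBS (1.00 equiv), 4 Å MS, toluene/CHCl3 1:1, −60 °C, dark; then THF/H2O/AcOH 1:1:1, NaOAc (2 equiv), −10 → 10 °C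
Reagents that add atoms: water O; N-bromosuccinimide O=C1CCC(=O)N1Br (its Br stays only in 15 and 16)
Why: Proposed new method: a catalytic enantioselective bromination/hydrative semipinacol rearrangement of an open-chain 2,3-dialkylindole, in which the quinuclidine N of the catalyst takes Br+ from NBS, the substrate docks through its indole and carbamate N–H bonds, and Br+ goes to one face of C3 (far more nucleophilic than the prenyl alkene or the benzofuran) to give (R)-15, which cannot rearomatise and resists ionisation next to C=N; buffered water then adds to C2 on the face of the smaller Br (anti to prenyl) to give (2R,3R)-16 with the aminoethyl chain antiperiplanar to C–Br, and lone-pair push from O and N drives the 1,2-shift of that chain from C2 to C3 with inversion and loss of bromide, forming the C3–CH2 bond, the lactam C=O and the (S) quaternary centre; the closest known reaction types are the racemic NBS/aqueous AcOH oxidative rearrangement of ring-fused indoles to spirooxindoles, the cinchona-catalysed asymmetric halogenation/semipinacol rearrangement of allylic alcohols and the (DHQD)2PHAL-catalysed halocyclisation of indolyl amides.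

Step 8
Reactants: 17 methyl {2-[(3S)-7-bromo-2'-(2-hydroxypropan-2-yl)-3-(3-methylbut-2-en-1-yl)-2-oxo-2,3-dihydro-1H-furo[2',3':4,5]indol-3-yl]ethyl}carbamate
Product: 19 2-[(3aS,8aS)-7-bromo-1-methyl-3a-(3-methylbut-2-en-1-yl)-1,2,3,3a,8,8a-hexahydrofuro[2',3':4,5]pyrrolo[2,3-b]indol-2'-yl]propan-2-ol (CNP0306513.1), via (S)-indolenine amine 18 (not isolated)
Conditions: AlH3·NMe2Et (0.5 M in toluene, 8 equiv), THF, 0 → 40 °C; Na2SO4·10H2O quench
Reagents that add atoms: none
Why: Hydride reductive cyclisation of an oxindole carbamate, in which alane turns NHCO2Me into NHMe and the lactam into the C=N level, the tethered amine closes ring C faster than a second hydride arrives, the aryl bromide tolerates alane, and C8a can only be set cis to C3a (8aS) because a trans-fused 5,5-aminal is too strained.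

**Compound list**
1 | 3-aminophenol | Nc1cccc(O)c1 | starting material
2 | 5-amino-2-iodophenol | Nc1ccc(I)c(O)c1 | intermediate
3 | 5-amino-4-bromo-2-iodophenol | Nc1cc(O)c(I)cc1Br | intermediate
4 | 2-methylbut-3-yn-2-ol | CC(C)(O)C#C | starting material
5 | 5-amino-4-bromo-2-(3-hydroxy-3-methylbut-1-yn-1-yl)phenol | CC(C)(O)C#Cc1cc(Br)c(N)cc1O | intermediate
6 | 2-(6-amino-5-bromo-1-benzofuran-2-yl)propan-2-ol | CC(C)(O)c1cc2cc(Br)c(N)cc2o1 | intermediate
7 | 2-(6-amino-5-bromo-7-iodo-1-benzofuran-2-yl)propan-2-ol | CC(C)(O)c1cc2cc(Br)c(N)c(I)c2o1 | intermediate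
8 | but-3-yn-1-amine | C#CCCN | starting material
9 | methyl chloroformate | COC(=O)Cl | starting material
10 | methyl but-3-yn-1-ylcarbamate | C#CCCNC(=O)OC | intermediate
11 | methyl {4-[6-amino-5-bromo-2-(2-hydroxypropan-2-yl)-1-benzofuran-7-yl]but-3-yn-1-yl}carbamate | CC(C)(O)c1cc2cc(Br)c(N)c(C#CCCNC(=O)OC)c2o1 | intermediate
12 | methyl {2-[7-bromo-2'-(2-hydroxypropan-2-yl)-1H-furo[2',3':4,5]indol-2-yl]ethyl}carbamate (C3–H) | COC(=O)NCCc1cc2c([nH]1)c(Br)cc1cc(C(C)(C)O)oc12 | intermediate
13 | 3-methylbut-2-en-1-ol (prenol) | CC(C)=CCO | starting material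
14 | 3-prenyl derivative of 12 | COC(=O)NCCc1[nH]c2c(Br)cc3cc(C(C)(C)O)oc3c2c1CC=C(C)C | intermediate
15 | (3R)-3,7-dibromo-3-prenyl-3H-indole (bromoindolenine) from 14 | CC(C)=CC[C@]1(Br)C(CCNC(=O)OC)=Nc2c(Br)cc3cc(C(C)(C)O)oc3c12 | intermediate
16 | (2R,3R)-3,7-dibromo-2-hydroxy-3-prenylindoline, C2 chain anti to C3–Br | CC(C)=CC[C@]1(Br)[C@](O)(CCNC(=O)OC)Nc2c(Br)cc3cc(C(C)(C)O)oc3c12 | intermediate
17 | (3S)-7-bromo-3-prenyl-3-[2-(methoxycarbonylamino)ethyl]oxindole with fused furan | CC(C)=CC[C@@]1(CCNC(=O)OC)C(=O)Nc2c(Br)cc3cc(C(C)(C)O)oc3c12 | intermediate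
18 | (3S)-7-bromo-3-[2-(methylamino)ethyl]-3-prenyl-3H-indole with fused furan | CC(C)=CC[C@@]1(CCNC)C=Nc2c(Br)cc3cc(C(C)(C)O)oc3c12 | intermediate
19 | (3aS,8aS) target CNP0306513.1 | CC(C)=CC[C@@]12CCN(C)[C@@H]1Nc1c(Br)cc3cc(C(C)(C)O)oc3c12 | target

**Totals**
Total step count: 8.
Longest linear sequence: 7 (steps 1, 2, 3, 5, 6, 7, 8).

**Steps most likely to fail**

Step 7 (the new step).
- Risks: modest ee, tautomerisation of 15 to a 2-alkylidene indoline, or bromohydrin formation at the prenyl group.
- Fallback (known chemistry), setting out from 14: the classical one-flask oxidative rearrangement (NBS, THF/H2O/AcOH, 0 °C) gives the racemic oxindole F1.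
- Preparative chiral SFC on an amylose tris(3,5-dimethylphenylcarbamate) phase separates 17 from the (R)-oxindole F2.
- The absolute configuration is fixed by anomalous-dispersion X-ray on bromine. The route is rejoined at 17.

Step 1.
- Risk: the first halogenation may not be clean para to NH2. This would give Br/I positional isomers that are hard to separate.
- Fallback, setting out from 1, switches the directing power with a protecting group. Boc2O gives tert-butyl (3-hydroxyphenyl)carbamate F3, in which OH is the strongest donor.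
- NBS then brominates para to OH to give tert-butyl (2-bromo-5-hydroxyphenyl)carbamate F4.
- NIS iodinates the unhindered ortho position of the phenol to give tert-butyl (2-bromo-5-hydroxy-4-iodophenyl)carbamate F5. Bromine goes on before iodine, so no halogen exchange can occur.
- HCl in dioxane followed by neutralisation removes the Boc group. The route is rejoined at 3.

Step 8.
- Risks: over-reduction of 18 to the ring-opened indoline, or partial debromination.
- Fallback, setting out from 17, splits the two reductions. [Ir(coe)2Cl]2 (coe = cyclooctene, 1 mol %) with Et2SiH2 takes only the secondary lactam to the imine level, giving the (S)-3H-indole carbamate F6.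
- On work-up with K2CO3/MeOH and then PPTS, F6 closes to the N1-methoxycarbonyl pyrroloindoline F7.
- Only then does AlH3·NMe2Et convert NCO2Me into NMe on the closed aminal. The route is rejoined at 19.

**Further compounds**
F1 | step 7 | racemic 7-bromo-3-prenyl-3-[2-(methoxycarbonylamino)ethyl]oxindole with fused furan | CC(C)=CCC1(CCNC(=O)OC)C(=O)Nc2c(Br)cc3cc(C(C)(C)O)oc3c12
F2 | step 7 | (3R)-enantiomer of 17 | CC(C)=CC[C@]1(CCNC(=O)OC)C(=O)Nc2c(Br)cc3cc(C(C)(C)O)oc3c12
F3 | step 1 | tert-butyl (3-hydroxyphenyl)carbamate | CC(C)(C)OC(=O)Nc1cccc(O)c1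
F4 | step 1 | tert-butyl (2-bromo-5-hydroxyphenyl)carbamate | CC(C)(C)OC(=O)Nc1cc(O)ccc1Br
F5 | step 1 | tert-butyl (2-bromo-5-hydroxy-4-iodophenyl)carbamate | CC(C)(C)OC(=O)Nc1cc(O)c(I)cc1Br
F6 | step 8 | (3S)-7-bromo-3-[2-(methoxycarbonylamino)ethyl]-3-prenyl-3H-indole with fused furan | CC(C)=CC[C@@]1(CCNC(=O)OC)C=Nc2c(Br)cc3cc(C(C)(C)O)oc3c12
F7 | step 8 | methyl (3aS,8aS)-7-bromo-3a-prenyl-hexahydropyrrolo[2,3-b]indole-1-carboxylate with fused furan | CC(C)=CC[C@@]12CCN(C(=O)OC)[C@@H]1Nc1c(Br)cc3cc(C(C)(C)O)oc3c12
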